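**Retrosynthetic overview**
- Target ⇒ (methacrylate off, both oxiranes off) 8‑hydroxy‑13‑acetoxy Z,Z‑germacratrien‑12,6‑olide; both epoxides are cis (Z‑alkene derived) and syn to O6/O8.
- Butenolide ⇒ intramolecular aldol condensation (C7=C11) of an O6‑bound 3‑acetoxypyruvate onto the C8 ketone; C6 and C8 carbinols from two CBS reductions.
- Ten‑membered ring ⇒ two‑carbon ring expansion: silyl‑transfer retro‑aldol fragmentation of a cis‑fused 1‑silyloxybicyclo[6.2.0]decadien‑9‑one, giving a 1,3‑dione equivalent whose two carbonyls stay differentiated.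
- Cyclobutanone ⇒ dichloroketene + silyl enol ether of 3,7‑dimethylcycloocta‑2,6‑dienone ⇒ allylic oxidation of 1,5‑dimethylcycloocta‑1,5‑diene ⇒ 2 × isoprene (both Z‑alkenes and both methyls come from here).
- Ring order: eight‑membered carbocycle, cyclobutanone, ten‑membered carbocycle, butenolide, two oxiranes.

Assumption: germacrane numbering (C1–C13) is used for the ten‑membered compounds; 7 and 8 are racemic (one enantiomer drawn); the enol ether C=C of 9, 10 and 13 is drawn E (ring carbons cis), its geometry is erased in step 8.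

**Step 1**
Reactants: 1 isoprene (2 equiv)
Product: 2 (1Z,5Z)-1,5-dimethylcycloocta-1,5-diene
Conditions: Ni(C8H12)2 [bis(cycloocta-1,5-diene)nickel] (0.5 mol%), P(OC6H4-2-C6H5)3 (0.5 mol%), toluene, 60 °C; 1,6-dimethyl regioisomer removed by spinning-band distillation
Reagents that add atoms: none
Why: Zerovalent nickel with a bulky phosphite couples two isoprenes head-to-tail through a bis-allyl nickelacycle and reductive elimination closes the eight-membered ring, whose two trisubstituted alkenes are necessarily Z and already carry the methyls of C4 and C10 (nickel-catalysed [4+4] cyclodimerisation).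

**Step 2**
Reactants: 2 (1Z,5Z)-1,5-dimethylcycloocta-1,5-diene
Product: 3 (2Z,6Z)-3,7-dimethylcycloocta-2,6-dien-1-one
Conditions: Rh2(C6H10NO)4 (dirhodium tetracaprolactamate, 1 mol%), t-BuOOH (5 equiv), CH2Cl2, rt, stopped at ca. 50% conversion, 2 recycled
Reagents that add atoms: tert-butyl hydroperoxide, CC(C)(C)OO
Why: In this dirhodium-catalysed radical allylic oxidation the tert-butylperoxyl radical abstracts H from the CH2 next to the =CH terminus (tertiary-ended allyl radical), capture at the secondary terminus and collapse give the β-methyl enone with both Z ring alkenes intact, and the C2 symmetry of 2 makes the two such CH2 groups equivalent.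

**Step 3**
Reactants: 3 (2Z,6Z)-3,7-dimethylcycloocta-2,6-dien-1-one
Product: 4 (1Z,3E,5Z)-1,5-dimethyl-3-(triethylsilyloxy)cycloocta-1,3,5-triene (all ring double bonds cis)
Conditions: LiN(i-Pr)2 (1.1 equiv), THF, −78 °C; Et3SiCl, −78 → 0 °C; cold pentane work-up, used at once
Reagents that add atoms: chlorotriethylsilane, CC[Si](Cl)(CC)CC
Why: Kinetic deprotonation of the β-methyl enone occurs at the α′-CH2 (also allylic) and O-silylation gives the cross-conjugated silyl enol ether, which is kept at or below 0 °C to avoid 6π-electrocyclisation of the cis,cis,cis-triene (kinetic enolate trapping).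

**Step 4**
Reactants: 4 (1Z,3E,5Z)-1,5-dimethyl-3-(triethylsilyloxy)cycloocta-1,3,5-triene; 5 dichloroacetyl chloride
Product: 8 rac-(1S,2Z,6Z,8S)-3,7-dimethyl-1-(triethylsilyloxy)bicyclo[6.2.0]deca-2,6-dien-9-one (cis-fused), via dichloroketene 6 (not isolated), via dichlorocyclobutanone adduct 7 (not isolated)
Conditions: Cl2CHCOCl, Et3N, hexane, 0 °C → rt; filter, concentrate; then Zn dust, AcOH, i-PrOH, 0 °C → rt
Reagents that add atoms: none
Why: Dichloroketene adds [2+2] to the silyl enol ether C=C (the tub-shaped triene keeps it largely out of conjugation with the flanking alkenes), the ketene carbonyl carbon bonding to the enol β-carbon and ring closure on the oxocarbenium carbon giving the cis-fused cyclobutanone as a racemate, and zinc then removes both chlorines so that the later fragmentation breaks the ring-fusion bond (ketene–silyl enol ether cycloaddition, reductive dechlorination).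

**Step 5**
Reactants: 8 rac-(1S,2Z,6Z,8S)-3,7-dimethyl-1-(triethylsilyloxy)bicyclo[6.2.0]deca-2,6-dien-9-one
Product: 10 (1R,2Z,6Z,8E)-3,7-dimethyl-9-(triethylsilyloxy)cyclodeca-2,6,8-trien-1-ol, via silyl trienone 9 (not isolated)
Conditions: Et3SiOTf (5 mol%), 2,6-di-tert-butyl-4-methylpyridine (10 mol%), CH2Cl2, −78 °C; Et3N (0.1 equiv); then (S)-Me-CBS oxazaborolidine (20 mol%), catecholborane (1.5 equiv), toluene, −78 → −40 °C; pH 7 buffer
Reagents that add atoms: none
Why: Proposed new method: the silyl triflate activates the cyclobutanone carbonyl, the lone pair of the silyloxy oxygen on the adjacent quaternary carbon expels the ring-fusion C–C bond (Grob-type heterolysis, strain-driven) to give the ten-membered ring as a regiodefined dienol silyl ether while the silyl group is relayed from O6 to O8 in a chain, so the two carbonyls of the 1,3-dione stay differentiated and both stereocentres of 8 vanish (9 is achiral), and the free conjugated C6 ketone is reduced in the same flask by (S)-CBS/catecholborane (alkenyl as large group) to the 1R alcohol; the closest known chemistry is the Lewis-acid cleavage of 3-alkoxycyclobutanones to 1,4-zwitterions and the acid- or fluoride-induced retro-aldol ring expansion of 3-silyloxybicyclo[n.2.0]alkanones to 1,3-diones, combined with a Corey–Bakshi–Shibata reduction.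

**Step 6**
Reactants: 11 3-bromo-2-oxopropanoic acid (bromopyruvic acid)
Product: 12 3-(acetyloxy)-2-oxopropanoic acid
Conditions: KOAc (1.05 equiv), AcOH, 50 °C
Reagents that add atoms: potassium acetate, CC(=O)[O-].[K+]
Why: SN2 displacement of the activated α-bromo ketone by acetate gives the acetoxymethyl ketone that becomes C13–OAc (nucleophilic substitution).

**Step 7**
Reactants: 10 (1R,2Z,6Z,8E)-3,7-dimethyl-9-(triethylsilyloxy)cyclodeca-2,6,8-trien-1-ol; 12 3-(acetyloxy)-2-oxopropanoic acid
Product: 13 (1R,2Z,6Z,8E)-3,7-dimethyl-9-(triethylsilyloxy)cyclodeca-2,6,8-trien-1-yl 3-(acetyloxy)-2-oxopropanoate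
Conditions: DCC (1.1 equiv), DMAP (5 mol%), CH2Cl2, −20 → 0 °C
Reagents that add atoms: none
Why: Steglich esterification of the allylic alcohol with the α-keto acid ties C11–C13 to O6, which fixes the lactone regiochemistry later, while the silyl dienol ether is inert and the carbinol centre is untouched.

**Step 8**
Reactants: 13 (1R,2Z,6Z,8E)-3,7-dimethyl-9-(triethylsilyloxy)cyclodeca-2,6,8-trien-1-yl 3-(acetyloxy)-2-oxopropanoate
Product: 16 (6S)-13-acetoxy-8-oxogermacra-1(10)Z,4Z,7(11)-trien-12,6-olide, via keto ester 14 (not isolated), via aldol lactone 15 (not isolated)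
Conditions: TsOH·H2O (0.2 equiv), water-saturated CH2Cl2, 0 °C → rt; then 4 Å molecular sieves
Reagents that add atoms: none
Why: Acid hydrolysis of the silyl dienol ether (α-protonation keeps the C1(10) alkene out of conjugation) unmasks the C8 ketone, whose enol adds 5-exo to the activated α-keto ester carbonyl (the seven-ring alternative from C9 is disfavoured) and dehydration gives the tetrasubstituted C7=C11 butenolide, Brønsted acid being chosen so that no enolate forms that could expel the β-acyloxy group or epimerise C6 (intramolecular aldol condensation).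

**Step 9**
Reactants: 16 (6S)-13-acetoxy-8-oxogermacra-1(10)Z,4Z,7(11)-trien-12,6-olide
Product: 17 (6S,8R)-13-acetoxy-8-hydroxygermacra-1(10)Z,4Z,7(11)-trien-12,6-olide
Conditions: (S)-Me-CBS oxazaborolidine (20 mol%), catecholborane (1.5 equiv), toluene/CH2Cl2, −78 °C
Reagents that add atoms: none
Why: In this CBS reduction the α-branched alkenyl (butenolide) carbon acts as the large group and C9H2 as the small one, so the (S)-catalyst delivers hydride under reagent control to give the 8R carbinol (O8 cis to O6), and the non-basic medium leaves the acidic H6 and the allylic acetate untouched.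

**Step 10**
Reactants: 17 (6S,8R)-13-acetoxy-8-hydroxygermacra-1(10)Z,4Z,7(11)-trien-12,6-olide
Product: 18 (1R,4S,5R,6R,8R,10S)-13-acetoxy-1,10:4,5-diepoxy-8-hydroxygermacr-7(11)-en-12,6-olide
Conditions: VO(C5H7O2)2 (vanadyl acetylacetonate, 5 mol%), t-BuOOH (2.5 equiv, in decane), CH2Cl2, 0 °C → rt
Reagents that add atoms: tert-butyl hydroperoxide, CC(C)(C)OO
Why: The pentavalent vanadium alkoxide of the C8 alcohol delivers peroxide oxygen to the near face of the homoallylic C1(10) and the bishomoallylic C4(5) Z-alkenes, so both cis-epoxides form syn to O8 (and to the cis-disposed O6), while the electron-poor butenolide alkene is inert (hydroxyl-directed vanadium-catalysed epoxidation).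

**Step 11**
Reactants: 18 (1R,4S,5R,6R,8R,10S)-13-acetoxy-1,10:4,5-diepoxy-8-hydroxygermacr-7(11)-en-12,6-olide; 19 methacryloyl chloride
Product: 20 (1R,4S,5R,6R,8R,10S)-13-acetoxy-1,10:4,5-diepoxy-8-(2-methylprop-2-enoyloxy)germacr-7(11)-en-12,6-olide (target)
Conditions: CH2=C(CH3)COCl, Et3N, DMAP (5 mol%), CH2Cl2, −20 → 0 °C
Reagents that add atoms: none
Why: DMAP-catalysed acylation of the C8 alcohol at low temperature and short time (to avoid deprotonation at C6) installs the methacrylate without touching any stereocentre.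

**Compound list**
1 | isoprene (2-methylbuta-1,3-diene) | C=CC(C)=C | starting material
2 | (1Z,5Z)-1,5-dimethylcycloocta-1,5-diene | C1/C(C)=C\CC/C(C)=C\C1 | intermediate
3 | (2Z,6Z)-3,7-dimethylcycloocta-2,6-dien-1-one | C1/C(C)=C\C(=O)C/C(C)=C\C1 | intermediate
4 | (1Z,3E,5Z)-1,5-dimethyl-3-(triethylsilyloxy)cycloocta-1,3,5-triene | C1/C(C)=C\C(O[Si](CC)(CC)CC)=C/C(C)=C\C1 | intermediate
5 | dichloroacetyl chloride | ClC(Cl)C(Cl)=O | starting material
6 | dichloroketene | ClC(Cl)=C=O | intermediate
7 | rac-(1S,2Z,6Z,8S)-10,10-dichloro-3,7-dimethyl-1-(triethylsilyloxy)bicyclo[6.2.0]deca-2,6-dien-9-one (cis-fused) | O=C1C(Cl)(Cl)[C@]2(O[Si](CC)(CC)CC)/C=C(C)\CC/C=C(C)\[C@H]12 | intermediate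
8 | rac-(1S,2Z,6Z,8S)-3,7-dimethyl-1-(triethylsilyloxy)bicyclo[6.2.0]deca-2,6-dien-9-one (cis-fused) | O=C1C[C@]2(O[Si](CC)(CC)CC)/C=C(C)\CC/C=C(C)\[C@H]12 | intermediate
9 | (2Z,6Z,8E)-3,7-dimethyl-9-(triethylsilyloxy)cyclodeca-2,6,8-trien-1-one | CC[Si](CC)(CC)O/C1=C/C(C)=C\CC/C(C)=C\C(=O)C1 | intermediate
10 | (1R,2Z,6Z,8E)-3,7-dimethyl-9-(triethylsilyloxy)cyclodeca-2,6,8-trien-1-ol | CC[Si](CC)(CC)O/C1=C/C(C)=C\CC/C(C)=C\[C@H](O)C1 | intermediate
11 | 3-bromo-2-oxopropanoic acid | OC(=O)C(=O)CBr | starting material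
12 | 3-(acetyloxy)-2-oxopropanoic acid | CC(=O)OCC(=O)C(=O)O | intermediate
13 | (1R,2Z,6Z,8E)-3,7-dimethyl-9-(triethylsilyloxy)cyclodeca-2,6,8-trien-1-yl 3-(acetyloxy)-2-oxopropanoate | CC[Si](CC)(CC)O/C1=C/C(C)=C\CC/C(C)=C\[C@H](OC(=O)C(=O)COC(C)=O)C1 | intermediate
14 | (1R,2Z,6Z)-3,7-dimethyl-9-oxocyclodeca-2,6-dien-1-yl 3-(acetyloxy)-2-oxopropanoate | O=C1C/C(C)=C\CC/C(C)=C\[C@H](OC(=O)C(=O)COC(C)=O)C1 | intermediate
15 | (6S)-13-acetoxy-11-hydroxy-8-oxogermacra-1(10)Z,4Z-dien-12,6-olide (mixture at C7 and C11) | O=C1C/C(C)=C\CC/C(C)=C\[C@@H]2OC(=O)C(O)(COC(C)=O)C12 | intermediate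
16 | (6S)-13-acetoxy-8-oxogermacra-1(10)Z,4Z,7(11)-trien-12,6-olide | O=C1C/C(C)=C\CC/C(C)=C\[C@@H]2OC(=O)C(COC(C)=O)=C12 | intermediate
17 | (6S,8R)-13-acetoxy-8-hydroxygermacra-1(10)Z,4Z,7(11)-trien-12,6-olide | O[C@@H]1C/C(C)=C\CC/C(C)=C\[C@@H]2OC(=O)C(COC(C)=O)=C12 | intermediate
18 | (1R,4S,5R,6R,8R,10S)-13-acetoxy-1,10:4,5-diepoxy-8-hydroxygermacr-7(11)-en-12,6-olide | O[C@@H]1C[C@]2(C)O[C@@H]2CC[C@]2(C)O[C@@H]2[C@@H]2OC(=O)C(COC(C)=O)=C21 | intermediate
19 | methacryloyl chloride | C=C(C)C(Cl)=O | starting material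
20 | (1R,4S,5R,6R,8R,10S)-13-acetoxy-1,10:4,5-diepoxy-8-(2-methylprop-2-enoyloxy)germacr-7(11)-en-12,6-olide | C=C(C)C(=O)O[C@@H]1C[C@]2(C)O[C@@H]2CC[C@]2(C)O[C@@H]2[C@@H]2OC(=O)C(COC(C)=O)=C21 | target

**Step count and risks**
Total step count: 11. Longest linear sequence: 10 (steps 1–5 and 7–11).

Steps most likely to fail:

Step 2 (site selectivity among six allylic positions and over-oxidation of a symmetrical diene). The fallback sets out from 2 and comes back at 3, replacing direct C–H oxidation by an epoxide-based oxidative transposition. m-Chloroperoxybenzoic acid (1 equiv, CH2Cl2, 0 °C) gives the racemic cis-monoepoxide rac-(1S,8R,4Z)-1,5-dimethyl-9-oxabicyclo[6.1.0]non-4-ene F1. PhSeSePh/NaBH4 in EtOH opens it at the secondary carbon to the trans-hydroxy selenide rac-(1S,8S,4Z)-1,5-dimethyl-8-(phenylselanyl)cyclooct-4-en-1-ol F2. H2O2 oxidation and syn-elimination away from the carbinol give the tertiary allylic alcohol rac-(2Z,5Z)-1,5-dimethylcycloocta-2,5-dien-1-ol F3. Pyridinium chlorochromate, (C5H5NH)[CrO3Cl], then effects the 1,3-oxidative transposition (Babler–Dauben) to 3.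

Step 5 (the proposed new silyl-transfer ring expansion; the main threats are cleavage of the other cyclobutane bond and transannular vinylogous aldol reaction of 9 before reduction). The fallback sets out from 8 and comes back at 14, using only known chemistry. Hydrolytic retro-aldol ring expansion (AcOH, H2O, i-PrOH, 50 °C) gives (4Z,8Z)-5,9-dimethylcyclodeca-4,8-diene-1,3-dione F4. Transfer hydrogenation with RuCl(p-cymene)[(R,R)-TsDPEN] in HCO2H–Et3N reduces the conjugated (alkenyl) ketone in preference to the dialkyl ketone and gives (3Z,7Z,9R)-9-hydroxy-3,7-dimethylcyclodeca-3,7-dien-1-one F5. Esterification with 12 (DCC, DMAP) gives 14, which is cyclised under the acid conditions of step 8.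

Step 10 (facial selectivity of two epoxidations on a flexible ten-membered ring, one of them directed only from the bishomoallylic position). The fallback sets out from 17 and comes back at 18, switching from substrate direction to catalyst control. Shi epoxidation with the D-fructose-derived ketone, KHSO5 (Oxone) and K2CO3 buffer in MeCN–dimethoxymethane–water at 0 °C is used. Both Z-trisubstituted alkenes require the same local sense of oxygen delivery (S at the methyl-bearing carbon, R at the CH), so one ketone enantiomer serves both, and the electron-poor butenolide alkene is not attacked.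

Further compounds
F1 | step 2 | rac-(1S,8R,4Z)-1,5-dimethyl-9-oxabicyclo[6.1.0]non-4-ene | C1/C(C)=C\CC[C@]2(C)O[C@@H]2C1
F2 | step 2 | rac-(1S,8S,4Z)-1,5-dimethyl-8-(phenylselanyl)cyclooct-4-en-1-ol | C1/C(C)=C\CC[C@](C)(O)[C@@H]([Se]c2ccccc2)C1
F3 | step 2 | rac-(2Z,5Z)-1,5-dimethylcycloocta-2,5-dien-1-ol | C[C@@]1(O)/C=C\C/C(C)=C\CC1
F4 | step 5 | (4Z,8Z)-5,9-dimethylcyclodeca-4,8-diene-1,3-dione | O=C1C/C(C)=C\CC/C(C)=C\C(=O)C1
F5 | step 5 | (3Z,7Z,9R)-9-hydroxy-3,7-dimethylcyclodeca-3,7-dien-1-one | O=C1C/C(C)=C\CC/C(C)=C\[C@H](O)C1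
F0 | step 10 | none | none
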